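**Retrosynthetic overview**

1. Numbering used: decalin core C1–C10 as in labdanes (C4 = CMe2, C5 = fusion CH, C10 = fusion C–CH3, C8=C9 = ring alkene, C9 carries the chain C11–C17, C17 = CH(CH3)CO2Me). The route rests on one feature: H-5 and the C10 methyl are cis, and quaternary C10 is flanked by the tetrasubstituted C8=C9 bond of ring B and, across ring A, by the C4 gem-dimethyl. This is the product pattern of an oxy-Cope shift of a 2-vinylbicyclo[2.2.2]oct-5-en-2-ol.
2. Side chain: C14–C15 by Suzuki coupling of an (E)-iodoalkene (C13 methyl and C14 iodide from carboalumination of a C13≡C14 alkyne) with an (E)-alkenylboronate from methyl (S)-3-hydroxy-2-methylpropanoate, which supplies C17; the ester is made last by oxidation and methylation.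
3. Core: the C3 carbonyl is removed by Wolff–Kishner reduction; the C1–C10 bond and ring A come from the anionic oxy-Cope shift, which cleaves the C3–C8 cage bond.
4. Cage: vinyl addition and gem-dimethylation on a bicyclo[2.2.2]octenone obtained by a catalytic enantioselective Diels–Alder reaction (sets C5) of a 1,2,3-trisubstituted cyclohexadiene with trifluoroethyl acrylate, then oxidative decarboxylation.
5. Ring order: the cyclohexadiene ring (becomes ring B), then the bicyclo[2.2.2]octene cage, then ring A.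

Key step: step 10

Abbreviations: TBS = tert-butyldimethylsilyl; Bpin = 4,4,5,5-tetramethyl-1,3,2-dioxaborolan-2-yl; Tf = trifluoromethanesulfonyl.

Assumption on step 5: the (S)-prolinol-derived catalyst is specified on the premise that the (S)-catalyst adds dienes to the Si face of the acrylate α-carbon (α-C–H···O binding model); if the sense proves opposite, the (R)-catalyst is used and nothing else changes.

**Route**

Step 1
Reactants: 1 ethyl 2-methyl-4-oxocyclohex-2-ene-1-carboxylate (racemic); 2 (3-bromopropoxy)(tert-butyl)dimethylsilane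
Product: 4 ethyl 3-[3-(tert-butyldimethylsilyloxy)propyl]-2-methyl-4-oxocyclohex-2-ene-1-carboxylate (racemic), via potassium dienolate 3 (not isolated)
Conditions: KOtBu (1.0 equiv), t-BuOH, 25 °C; then 2, NaI (cat.), 80 °C
Reagents that add atoms: none
Why: Alkylation of a vinylogous β-keto ester, in which deprotonation at C1 gives the extended dienolate that should react with the primary bromide by SN2 at the α-carbon between the ketone and the methyl-bearing carbon; the racemic C1 centre is removed in step 2.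

Step 2
Reactants: 4 ethyl 3-[3-(tert-butyldimethylsilyloxy)propyl]-2-methyl-4-oxocyclohex-2-ene-1-carboxylate
Product: 6 2-[3-(tert-butyldimethylsilyloxy)propyl]-3-methylcyclohex-2-en-1-one, via keto acid 5 (not isolated)
Conditions: LiOH·H2O, THF/MeOH/H2O, 40 °C; AcOH to pH 5; toluene, 100 °C
Reagents that add atoms: none
Why: Saponification followed by thermal decarboxylation of the vinylogous β-keto acid through its dienol should give the 2,3-disubstituted cyclohexenone, and the mild base and buffered acidification are chosen to spare the primary silyl ether.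

Step 3
Reactants: 6 2-[3-(tert-butyldimethylsilyloxy)propyl]-3-methylcyclohex-2-en-1-one
Product: 8 6-[3-(tert-butyldimethylsilyloxy)propyl]-5-methylcyclohexa-1,5-dien-1-yl trifluoromethanesulfonate, via lithium dienolate 7 (not isolated)
Conditions: LiN(i-Pr)2 (1.1 equiv), THF, −78 °C; PhNTf2, −78 → 0 °C
Reagents that add atoms: N-phenylbis(trifluoromethanesulfonimide), O=S(=O)(N(c1ccccc1)S(=O)(=O)C(F)(F)F)C(F)(F)F
Why: Kinetic deprotonation of the enone at the α′ methylene gives the cross-conjugated dienolate, which should be trapped on oxygen in a standard enol triflate formation.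

Step 4
Reactants: 8 6-[3-(tert-butyldimethylsilyloxy)propyl]-5-methylcyclohexa-1,5-dien-1-yl trifluoromethanesulfonate
Product: 9 tert-butyl[3-(2,6-dimethylcyclohexa-1,5-dien-1-yl)propoxy]dimethylsilane (2-substituted 1,3-dimethylcyclohexa-1,3-diene)
Conditions: MeMgBr (1.5 equiv), Fe(acac)3 (5 mol%), THF/NMP, −30 → 0 °C
Reagents that add atoms: methylmagnesium bromide, C[Mg]Br
Why: Iron-catalysed Kumada-type cross-coupling of an alkenyl triflate with a methyl Grignard reagent should replace OTf by CH3 without moving the diene, and the silyl ether is inert.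

Step 5
Reactants: 9 tert-butyl[3-(2,6-dimethylcyclohexa-1,5-dien-1-yl)propoxy]dimethylsilane; 10 2,2,2-trifluoroethyl acrylate
Product: 11 2,2,2-trifluoroethyl (1S,2R,4R)-6-[3-(tert-butyldimethylsilyloxy)propyl]-1,5-dimethylbicyclo[2.2.2]oct-5-ene-2-carboxylate (ester syn to the C5=C6 bridge)
Conditions: (S)-o-tolyl oxazaborolidine from (S)-α,α-diphenylprolinol, C24H24BNO (20 mol%), Tf2NH (17 mol%), 10 (2 equiv), CH2Cl2, −78 → −20 °C; minor exo adduct removed by chromatography
Reagents that add atoms: none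
Why: Enantioselective Diels–Alder reaction under chiral oxazaborolidinium catalysis, in which the unsubstituted diene terminus (largest HOMO coefficient, reinforced by the 1- and 3-methyl groups, and leading to a doubly tertiary allyl cation in the asynchronous transition state) bonds to the acrylate β-carbon so that the ester carbon joins the methyl-bearing terminus, while the catalyst exposes one face of the bound acrylate and the endo approach then fixes both bridgeheads C1 and C4; the exo adduct must be removed because it would lead to the antipodal ketone.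

Step 6
Reactants: 11 2,2,2-trifluoroethyl (1S,2R,4R)-6-[3-(tert-butyldimethylsilyloxy)propyl]-1,5-dimethylbicyclo[2.2.2]oct-5-ene-2-carboxylate
Product: 12 (1S,2R,4R)-6-[3-(tert-butyldimethylsilyloxy)propyl]-1,5-dimethylbicyclo[2.2.2]oct-5-ene-2-carboxylic acid
Conditions: LiOH, THF/H2O, 0 → 23 °C; 0.5 M HCl to pH 4, 0 °C
Reagents that add atoms: lithium hydroxide, [Li+].[OH-]
Why: Saponification of the activated trifluoroethyl ester, in which epimerisation at C2 is of no consequence because C2 becomes the carbonyl carbon in step 7.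

Step 7
Reactants: 12 (1S,2R,4R)-6-[3-(tert-butyldimethylsilyloxy)propyl]-1,5-dimethylbicyclo[2.2.2]oct-5-ene-2-carboxylic acid
Product: 15 (1R,4R)-6-[3-(tert-butyldimethylsilyloxy)propyl]-1,5-dimethylbicyclo[2.2.2]oct-5-en-2-one, via dilithium enediolate 13 (not isolated), via hydroperoxy acid 14 (not isolated)
Conditions: LiN(i-Pr)2 (2.5 equiv), THF/DMPU, 0 → 40 °C; O2 (1 atm), −78 → 0 °C; 0.5 M HCl to pH 4, 0 °C; crude, Me2NCH(OMe)2, CH2Cl2, 0 → 23 °C
Reagents that add atoms: dioxygen, O=O
Why: Oxidative decarboxylation of a carboxylic acid dianion, in which oxygenation at C2 gives the α-hydroperoxy acid and carboxyl activation by the formamide acetal should trigger decarboxylative fragmentation to the ketone, leaving both bridgehead centres untouched.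

Step 8
Reactants: 15 (1R,4R)-6-[3-(tert-butyldimethylsilyloxy)propyl]-1,5-dimethylbicyclo[2.2.2]oct-5-en-2-one
Product: 19 (1R,4S)-6-[3-(tert-butyldimethylsilyloxy)propyl]-1,3,3,5-tetramethylbicyclo[2.2.2]oct-5-en-2-one, via potassium enolate 16 (not isolated), via monomethyl ketone 17 (not isolated), via potassium enolate 18 (not isolated)
Conditions: KOtBu (3 equiv), MeI (6 equiv), THF, 0 → 23 °C
Reagents that add atoms: iodomethane, CI
Why: Exhaustive enolate C-methylation by SN2 on iodomethane, regiochemically unambiguous because C3 is the only enolisable position (C1 is a quaternary bridgehead).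

Step 9
Reactants: 19 (1R,4S)-6-[3-(tert-butyldimethylsilyloxy)propyl]-1,3,3,5-tetramethylbicyclo[2.2.2]oct-5-en-2-one
Product: 20 (1R,2S,4S)-6-[3-(tert-butyldimethylsilyloxy)propyl]-2-ethenyl-1,3,3,5-tetramethylbicyclo[2.2.2]oct-5-en-2-ol (vinyl syn to the C5=C6 bridge, hydroxyl syn to the C7–C8 bridge)
Conditions: CeCl3 (anhydrous, 3 equiv), CH2=CHMgBr (3 equiv), THF, −78 → 0 °C; aq. NH4Cl
Reagents that add atoms: vinylmagnesium bromide, C=C[Mg]Br
Why: Organocerium 1,2-addition to a hindered, non-enolisable ketone, in which the nucleophile should approach C2 from the side of the C5=C6 bridge because the other face is blocked by the inward hydrogens of the C7–C8 bridge, so the vinyl group ends syn to the alkene and the carbinol centre is set by the substrate.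

Step 10
Reactants: 20 (1R,2S,4S)-6-[3-(tert-butyldimethylsilyloxy)propyl]-2-ethenyl-1,3,3,5-tetramethylbicyclo[2.2.2]oct-5-en-2-ol
Product: 23 (4aS,8aS)-5-[3-(tert-butyldimethylsilyloxy)propyl]-1,1,4a,6-tetramethyl-3,4,4a,7,8,8a-hexahydronaphthalen-2(1H)-one (cis-fused; the target bicycle with a C3 ketone), via potassium alkoxide 21 (not isolated), via potassium enolate 22 (not isolated)
Conditions: KH (3 equiv), 18-crown-6 (3 equiv), THF, 0 → 66 °C; H2O, 0 °C
Reagents that add atoms: none
Why: The potassium alkoxide 21, freed from ion pairing by the crown ether, should undergo a [3,3]-sigmatropic shift of the 1,5-diene CH2=CH–C2(O−)–C1–C6=C5 in which the cage bond C1–C2 (future C8–C3) breaks and the vinyl terminus bonds to C5 (future C1–C10), giving enolate 22, which is protonated on work-up. The closest known reaction type is the anionic oxy-Cope rearrangement of 2-vinylbicyclo[2.2.2]oct-5-en-2-ols to cis-fused octalones. Ring A closes in a concerted pericyclic manner through the boat-like six-centre transition state enforced by the cage, the six-membered ring arising as the C1–C10 σ bond forms while the bicyclic bridge opens and the old cyclohexene becomes ring B with its alkene at C8=C9. The one new stereocentre, quaternary C10, is controlled by the substrate: the vinyl group can reach the alkene carbon only on the face that carries the carbinol bridge, so the new C1–C10 bond is cis to the C4–C5 bond and the C10 methyl ends cis to H-5, whose configuration was fixed in step 5. The step needs the [3,3] pathway to win over alkoxide fragmentation or a formal [1,3] shift and needs bond formation at a fully substituted alkene carbon; the syn-vinyl geometry holds the reacting termini close together, and release of cage strain together with formation of a delocalised enolate drives the shift. No other position is acidic or electrophilic under these conditions and the silyl ether is inert.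

Step 11
Reactants: 23 (4aS,8aS)-5-[3-(tert-butyldimethylsilyloxy)propyl]-1,1,4a,6-tetramethyl-3,4,4a,7,8,8a-hexahydronaphthalen-2(1H)-one
Product: 24 (4aS,8aS)-5-(3-hydroxypropyl)-1,1,4a,6-tetramethyl-3,4,4a,7,8,8a-hexahydronaphthalen-2(1H)-one
Conditions: Bu4NF (1.5 equiv), THF, 23 °C
Reagents that add atoms: none
Why: Fluoride-mediated cleavage of a primary silyl ether, which leaves the ketone and the tetrasubstituted alkene untouched and removes the group before the strongly basic reduction.

Step 12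
Reactants: 24 (4aS,8aS)-5-(3-hydroxypropyl)-1,1,4a,6-tetramethyl-3,4,4a,7,8,8a-hexahydronaphthalen-2(1H)-one
Product: 26 3-[(4aR,8aS)-2,5,5,8a-tetramethyl-3,4,4a,5,6,7,8,8a-octahydronaphthalen-1-yl]propan-1-ol, via hydrazone 25 (not isolated)
Conditions: N2H4·H2O, KOH, diethylene glycol, 130 °C, then 200 °C with removal of H2O
Reagents that add atoms: none
Why: Wolff–Kishner reduction in the Huang-Minlon modification, the standard way to remove a 3-keto group next to a 4,4-dimethyl carbon, with no epimerisable centre α to the carbonyl (C4 is quaternary, C2 is CH2) and an isolated tetrasubstituted alkene that should not migrate under base.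

Step 13
Reactants: 26 3-[(4aR,8aS)-2,5,5,8a-tetramethyl-3,4,4a,5,6,7,8,8a-octahydronaphthalen-1-yl]propan-1-ol
Product: 27 3-[(4aR,8aS)-2,5,5,8a-tetramethyl-3,4,4a,5,6,7,8,8a-octahydronaphthalen-1-yl]propanal
Conditions: Dess–Martin periodinane, CH2Cl2, 0 → 23 °C
Reagents that add atoms: none
Why: Dess–Martin oxidation of a primary alcohol to the aldehyde under neutral conditions that should not touch the electron-rich alkene.

Step 14
Reactants: 27 3-[(4aR,8aS)-2,5,5,8a-tetramethyl-3,4,4a,5,6,7,8,8a-octahydronaphthalen-1-yl]propanal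
Product: 28 4-[(4aR,8aS)-2,5,5,8a-tetramethyl-3,4,4a,5,6,7,8,8a-octahydronaphthalen-1-yl]but-1-yne
Conditions: dimethyl (1-diazo-2-oxopropyl)phosphonate, K2CO3, MeOH, 0 → 23 °C
Reagents that add atoms: dimethyl (1-diazo-2-oxopropyl)phosphonate, CC(=O)C(=[N+]=[N-])P(=O)(OC)OC
Why: Ohira–Bestmann variant of the Seyferth–Gilbert homologation, in which the diazomethylphosphonate anion formed in methanol adds to the aldehyde and the derived alkylidene carbene rearranges to the terminal alkyne (C13≡C14).

Step 15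
Reactants: 28 4-[(4aR,8aS)-2,5,5,8a-tetramethyl-3,4,4a,5,6,7,8,8a-octahydronaphthalen-1-yl]but-1-yne
Product: 30 (1E)-1-iodo-2-methyl-4-[(4aR,8aS)-2,5,5,8a-tetramethyl-3,4,4a,5,6,7,8,8a-octahydronaphthalen-1-yl]but-1-ene, via alkenylalane 29 (not isolated)
Conditions: AlMe3 (2.5 equiv), Cp2ZrCl2 (0.3 equiv), CH2Cl2, 0 → 23 °C; I2, THF, −30 → 0 °C
Reagents that add atoms: trimethylaluminium, C[Al](C)C; iodine, II
Why: Negishi zirconium-catalysed carboalumination adds CH3 and Al syn across the terminal alkyne with methyl on the internal carbon, and iodinolysis with retention should give the (E)-iodoalkene, which fixes the C13=C14 geometry.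

Step 16
Reactants: 31 methyl (S)-3-hydroxy-2-methylpropanoate
Product: 32 methyl (S)-3-(tert-butyldimethylsilyloxy)-2-methylpropanoate
Conditions: TBSCl, imidazole, CH2Cl2, 0 → 23 °C
Reagents that add atoms: tert-butyldimethylsilyl chloride, CC(C)(C)[Si](C)(C)Cl
Why: Imidazole-promoted silylation of a primary alcohol, which does not involve the α-stereocentre.

Step 17
Reactants: 32 methyl (S)-3-(tert-butyldimethylsilyloxy)-2-methylpropanoate
Product: 33 (S)-3-(tert-butyldimethylsilyloxy)-2-methylpropanal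
Conditions: i-Bu2AlH (1.05 equiv), CH2Cl2, −78 °C; MeOH, then aq. KNaC4H4O6
Reagents that add atoms: none
Why: Partial reduction of the ester should stop at the tetrahedral aluminium hemiacetal at −78 °C and release the aldehyde on work-up, and in the absence of base the α-stereocentre is kept.

Step 18
Reactants: 33 (S)-3-(tert-butyldimethylsilyloxy)-2-methylpropanal
Product: 34 tert-butyldimethyl{[(2R,3E)-2-methyl-4-(4,4,5,5-tetramethyl-1,3,2-dioxaborolan-2-yl)but-3-en-1-yl]oxy}silane
Conditions: Cl2CHBpin, CrCl2 (8 equiv), LiI (4 equiv), THF, 23 °C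
Reagents that add atoms: 2-(dichloromethyl)-4,4,5,5-tetramethyl-1,3,2-dioxaborolane, CC1(C)OB(C(Cl)Cl)OC1(C)C
Why: Takai–Utimoto borylolefination, in which a geminal dichromium reagent adds to the aldehyde and anti elimination should give the (E)-alkenylboronate, the weakly basic chromium species leaving the α-stereocentre intact.

Step 19
Reactants: 34 tert-butyldimethyl{[(2R,3E)-2-methyl-4-(4,4,5,5-tetramethyl-1,3,2-dioxaborolan-2-yl)but-3-en-1-yl]oxy}silane
Product: 35 (2R,3E)-2-methyl-4-(4,4,5,5-tetramethyl-1,3,2-dioxaborolan-2-yl)but-3-en-1-ol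
Conditions: camphorsulfonic acid (10 mol%), MeOH/CH2Cl2, 0 °C
Reagents that add atoms: none
Why: Acid-catalysed methanolysis of a primary silyl ether, which the pinacol boronate and the allylic stereocentre should tolerate, so that the coupling delivers the free alcohol directly.

Step 20
Reactants: 30 (1E)-1-iodo-2-methyl-4-[(4aR,8aS)-2,5,5,8a-tetramethyl-3,4,4a,5,6,7,8,8a-octahydronaphthalen-1-yl]but-1-ene; 35 (2R,3E)-2-methyl-4-(4,4,5,5-tetramethyl-1,3,2-dioxaborolan-2-yl)but-3-en-1-ol
Product: 36 (2R,3E,5E)-2,6-dimethyl-8-[(4aR,8aS)-2,5,5,8a-tetramethyl-3,4,4a,5,6,7,8,8a-octahydronaphthalen-1-yl]octa-3,5-dien-1-ol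
Conditions: PdCl2(dppf) (5 mol%; dppf = 1,1′-bis(diphenylphosphino)ferrocene), aq. K3PO4 (3 equiv), THF, degassed, 23 → 45 °C
Reagents that add atoms: none
Why: Suzuki–Miyaura coupling of an alkenyl iodide with an alkenylboronate forms C14–C15 with retention at both alkenes and should give the (13E,15E)-diene while the free alcohol and the allylic stereocentre are spectators.

Step 21
Reactants: 36 (2R,3E,5E)-2,6-dimethyl-8-[(4aR,8aS)-2,5,5,8a-tetramethyl-3,4,4a,5,6,7,8,8a-octahydronaphthalen-1-yl]octa-3,5-dien-1-ol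
Product: 38 (2R,3E,5E)-2,6-dimethyl-8-[(4aR,8aS)-2,5,5,8a-tetramethyl-3,4,4a,5,6,7,8,8a-octahydronaphthalen-1-yl]octa-3,5-dienoic acid, via dienal 37 (not isolated)
Conditions: TEMPO (0.2 equiv), PhI(OAc)2 (2.5 equiv), CH2Cl2/H2O, 0 → 23 °C
Reagents that add atoms: water, O
Why: Nitroxyl-catalysed oxidation with a hypervalent iodine co-oxidant should take the primary alcohol through the aldehyde hydrate to the acid under near-neutral conditions, which avoids epimerisation at C17 and migration of the diene into conjugation.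

Step 22
Reactants: 38 (2R,3E,5E)-2,6-dimethyl-8-[(4aR,8aS)-2,5,5,8a-tetramethyl-3,4,4a,5,6,7,8,8a-octahydronaphthalen-1-yl]octa-3,5-dienoic acid
Product: 39 methyl (2R,3E,5E)-2,6-dimethyl-8-[(4aR,8aS)-2,5,5,8a-tetramethyl-3,4,4a,5,6,7,8,8a-octahydronaphthalen-1-yl]octa-3,5-dienoate (target)
Conditions: Me3SiCHN2, toluene/MeOH, 0 °C
Reagents that add atoms: trimethylsilyldiazomethane, C[Si](C)(C)C=[N+]=[N-]
Why: Base-free methyl esterification with trimethylsilyldiazomethane in the presence of methanol should keep the α-stereocentre of the β,γ-unsaturated ester.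

**Compound list**

1 | ethyl 2-methyl-4-oxocyclohex-2-ene-1-carboxylate (racemic) | CCOC(=O)C1CCC(=O)C=C1C | starting material
2 | (3-bromopropoxy)(tert-butyl)dimethylsilane | CC(C)(C)[Si](C)(C)OCCCBr | starting material
3 | potassium 4-(ethoxycarbonyl)-3-methylcyclohexa-1,3-dien-1-olate (not isolated) | [K+].CCOC(=O)C1=C(C)C=C([O-])CC1 | intermediate
4 | ethyl 3-[3-(tert-butyldimethylsilyloxy)propyl]-2-methyl-4-oxocyclohex-2-ene-1-carboxylate (racemic) | CCOC(=O)C1CCC(=O)C(CCCO[Si](C)(C)C(C)(C)C)=C1C | intermediate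
5 | 3-[3-(tert-butyldimethylsilyloxy)propyl]-2-methyl-4-oxocyclohex-2-ene-1-carboxylic acid (not isolated) | OC(=O)C1CCC(=O)C(CCCO[Si](C)(C)C(C)(C)C)=C1C | intermediate
6 | 2-[3-(tert-butyldimethylsilyloxy)propyl]-3-methylcyclohex-2-en-1-one | CC1=C(CCCO[Si](C)(C)C(C)(C)C)C(=O)CCC1 | intermediate
7 | lithium 6-[3-(tert-butyldimethylsilyloxy)propyl]-5-methylcyclohexa-1,5-dien-1-olate (not isolated) | [Li+].[O-]C1=CCCC(C)=C1CCCO[Si](C)(C)C(C)(C)C | intermediate
8 | 6-[3-(tert-butyldimethylsilyloxy)propyl]-5-methylcyclohexa-1,5-dien-1-yl trifluoromethanesulfonate | CC1=C(CCCO[Si](C)(C)C(C)(C)C)C(OS(=O)(=O)C(F)(F)F)=CCC1 | intermediate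
9 | tert-butyl[3-(2,6-dimethylcyclohexa-1,5-dien-1-yl)propoxy]dimethylsilane | CC1=CCCC(C)=C1CCCO[Si](C)(C)C(C)(C)C | intermediate
10 | 2,2,2-trifluoroethyl acrylate | C=CC(=O)OCC(F)(F)F | starting material
11 | 2,2,2-trifluoroethyl (1S,2R,4R)-6-[3-(tert-butyldimethylsilyloxy)propyl]-1,5-dimethylbicyclo[2.2.2]oct-5-ene-2-carboxylate (ester syn to the C5=C6 bridge) | O=C(OCC(F)(F)F)[C@@H]1C[C@H]2CC[C@]1(C)C(CCCO[Si](C)(C)C(C)(C)C)=C2C | intermediate
12 | (1S,2R,4R)-6-[3-(tert-butyldimethylsilyloxy)propyl]-1,5-dimethylbicyclo[2.2.2]oct-5-ene-2-carboxylic acid | OC(=O)[C@@H]1C[C@H]2CC[C@]1(C)C(CCCO[Si](C)(C)C(C)(C)C)=C2C | intermediate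
13 | dilithium enediolate of acid 12 (not isolated) | [Li+].[Li+].[O-]C([O-])=C1C[C@H]2CC[C@]1(C)C(CCCO[Si](C)(C)C(C)(C)C)=C2C | intermediate
14 | 2-hydroperoxy derivative of acid 12, C2 configuration not controlled (not isolated) | OC(=O)C1(OO)C[C@H]2CC[C@]1(C)C(CCCO[Si](C)(C)C(C)(C)C)=C2C | intermediate
15 | (1R,4R)-6-[3-(tert-butyldimethylsilyloxy)propyl]-1,5-dimethylbicyclo[2.2.2]oct-5-en-2-one | O=C1C[C@H]2CC[C@]1(C)C(CCCO[Si](C)(C)C(C)(C)C)=C2C | intermediate
16 | potassium enolate of ketone 15 (not isolated) | [K+].[O-]C1=C[C@H]2CC[C@]1(C)C(CCCO[Si](C)(C)C(C)(C)C)=C2C | intermediate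
17 | 3-methyl derivative of ketone 15, C3 epimers (not isolated) | O=C1C(C)[C@H]2CC[C@]1(C)C(CCCO[Si](C)(C)C(C)(C)C)=C2C | intermediate
18 | potassium enolate of ketone 17 (not isolated) | [K+].[O-]C1=C(C)[C@H]2CC[C@]1(C)C(CCCO[Si](C)(C)C(C)(C)C)=C2C | intermediate
19 | (1R,4S)-6-[3-(tert-butyldimethylsilyloxy)propyl]-1,3,3,5-tetramethylbicyclo[2.2.2]oct-5-en-2-one | O=C1C(C)(C)[C@H]2CC[C@]1(C)C(CCCO[Si](C)(C)C(C)(C)C)=C2C | intermediate
20 | (1R,2S,4S)-6-[3-(tert-butyldimethylsilyloxy)propyl]-2-ethenyl-1,3,3,5-tetramethylbicyclo[2.2.2]oct-5-en-2-ol (vinyl syn to the C5=C6 bridge) | C=C[C@]1(O)C(C)(C)[C@H]2CC[C@]1(C)C(CCCO[Si](C)(C)C(C)(C)C)=C2C | intermediate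
21 | potassium alkoxide of carbinol 20 (not isolated) | [K+].C=C[C@]1([O-])C(C)(C)[C@H]2CC[C@]1(C)C(CCCO[Si](C)(C)C(C)(C)C)=C2C | intermediate
22 | potassium enolate of octalone 23 (not isolated) | [K+].CC(C)(C)[Si](C)(C)OCCCC1=C(C)CC[C@@H]2C(C)(C)C([O-])=CC[C@]12C | intermediate
23 | (4aS,8aS)-5-[3-(tert-butyldimethylsilyloxy)propyl]-1,1,4a,6-tetramethyl-3,4,4a,7,8,8a-hexahydronaphthalen-2(1H)-one (cis-fused) | CC(C)(C)[Si](C)(C)OCCCC1=C(C)CC[C@@H]2C(C)(C)C(=O)CC[C@]12C | intermediate
24 | (4aS,8aS)-5-(3-hydroxypropyl)-1,1,4a,6-tetramethyl-3,4,4a,7,8,8a-hexahydronaphthalen-2(1H)-one | OCCCC1=C(C)CC[C@@H]2C(C)(C)C(=O)CC[C@]12C | intermediate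
25 | hydrazone of ketone 24 (not isolated) | OCCCC1=C(C)CC[C@@H]2C(C)(C)C(=NN)CC[C@]12C | intermediate
26 | 3-[(4aR,8aS)-2,5,5,8a-tetramethyl-3,4,4a,5,6,7,8,8a-octahydronaphthalen-1-yl]propan-1-ol | OCCCC1=C(C)CC[C@@H]2C(C)(C)CCC[C@]12C | intermediate
27 | 3-[(4aR,8aS)-2,5,5,8a-tetramethyl-3,4,4a,5,6,7,8,8a-octahydronaphthalen-1-yl]propanal | O=CCCC1=C(C)CC[C@@H]2C(C)(C)CCC[C@]12C | intermediate
28 | 4-[(4aR,8aS)-2,5,5,8a-tetramethyl-3,4,4a,5,6,7,8,8a-octahydronaphthalen-1-yl]but-1-yne | C#CCCC1=C(C)CC[C@@H]2C(C)(C)CCC[C@]12C | intermediate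
29 | dimethyl[(1E)-2-methyl-4-(ring)but-1-en-1-yl]alane, ring as in 28 (not isolated) | C[Al](C)/C=C(\C)CCC1=C(C)CC[C@@H]2C(C)(C)CCC[C@]12C | intermediate
30 | (1E)-1-iodo-2-methyl-4-[(4aR,8aS)-2,5,5,8a-tetramethyl-3,4,4a,5,6,7,8,8a-octahydronaphthalen-1-yl]but-1-ene | I/C=C(\C)CCC1=C(C)CC[C@@H]2C(C)(C)CCC[C@]12C | intermediate
31 | methyl (S)-3-hydroxy-2-methylpropanoate | COC(=O)[C@@H](C)CO | starting material
32 | methyl (S)-3-(tert-butyldimethylsilyloxy)-2-methylpropanoate | COC(=O)[C@@H](C)CO[Si](C)(C)C(C)(C)C | intermediate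
33 | (S)-3-(tert-butyldimethylsilyloxy)-2-methylpropanal | O=C[C@@H](C)CO[Si](C)(C)C(C)(C)C | intermediate
34 | tert-butyldimethyl{[(2R,3E)-2-methyl-4-(4,4,5,5-tetramethyl-1,3,2-dioxaborolan-2-yl)but-3-en-1-yl]oxy}silane | CC1(C)OB(/C=C/[C@@H](C)CO[Si](C)(C)C(C)(C)C)OC1(C)C | intermediate
35 | (2R,3E)-2-methyl-4-(4,4,5,5-tetramethyl-1,3,2-dioxaborolan-2-yl)but-3-en-1-ol | CC1(C)OB(/C=C/[C@@H](C)CO)OC1(C)C | intermediate
36 | (2R,3E,5E)-2,6-dimethyl-8-[(4aR,8aS)-2,5,5,8a-tetramethyl-3,4,4a,5,6,7,8,8a-octahydronaphthalen-1-yl]octa-3,5-dien-1-ol | OC[C@H](C)/C=C/C=C(\C)CCC1=C(C)CC[C@@H]2C(C)(C)CCC[C@]12C | intermediate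
37 | (2R,3E,5E)-2,6-dimethyl-8-[(4aR,8aS)-2,5,5,8a-tetramethyl-3,4,4a,5,6,7,8,8a-octahydronaphthalen-1-yl]octa-3,5-dienal (not isolated) | O=C[C@H](C)/C=C/C=C(\C)CCC1=C(C)CC[C@@H]2C(C)(C)CCC[C@]12C | intermediate
38 | (2R,3E,5E)-2,6-dimethyl-8-[(4aR,8aS)-2,5,5,8a-tetramethyl-3,4,4a,5,6,7,8,8a-octahydronaphthalen-1-yl]octa-3,5-dienoic acid | OC(=O)[C@H](C)/C=C/C=C(\C)CCC1=C(C)CC[C@@H]2C(C)(C)CCC[C@]12C | intermediate
39 | methyl (2R,3E,5E)-2,6-dimethyl-8-[(4aR,8aS)-2,5,5,8a-tetramethyl-3,4,4a,5,6,7,8,8a-octahydronaphthalen-1-yl]octa-3,5-dienoate | COC(=O)[C@H](C)/C=C/C=C(\C)CCC1=C(C)CC[C@@H]2C(C)(C)CCC[C@]12C | target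

**Step count**

Total: 22 steps. Longest linear sequence: 18 steps (steps 1–15, then 20–22); the boronate branch is steps 16–19.

**Steps most likely to fail**

1. Step 10, the key step. At step 10 the alkoxide may cleave the C1–C2 cage bond heterolytically and collapse by a formal [1,3] shift or by protonation of the allyl anion instead of closing ring A, or bond formation at the fully substituted alkene carbon may be too slow. The fallback for step 10 sets out from 20 and comes back at 24. Silylation of the tertiary alcohol of 20 with Me3SiOTf and 2,6-lutidine in CH2Cl2 at −78 °C should give (1R,2S,4S)-6-[3-(tert-butyldimethylsilyloxy)propyl]-2-ethenyl-1,3,3,5-tetramethyl-2-(trimethylsilyloxy)bicyclo[2.2.2]oct-5-ene F1. Heating F1 without base in degassed 1,2-dichlorobenzene in a sealed, base-washed tube at about 230 °C should bring about the neutral siloxy-Cope [3,3] shift, which has no alkoxide fragmentation channel, and give (4aS,8aS)-5-[3-(tert-butyldimethylsilyloxy)propyl]-1,1,4a,6-tetramethyl-2-(trimethylsilyloxy)-1,4,4a,7,8,8a-hexahydronaphthalene F2. Bu4NF in THF should then remove both silyl groups from F2 and give hydroxy ketone 24, so the separate desilylation is no longer needed.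

2. Step 5. At step 5 facial discrimination by the catalyst may be insufficient on this trisubstituted diene, bond formation at the methyl-bearing diene terminus may be slow, or exo addition may erode optical purity once C2 is destroyed. The fallback for step 5 sets out from 9 and comes back at 12. Diene 9 is combined with (S)-3-acryloyl-4-benzyl-1,3-oxazolidin-2-one and Et2AlCl (1.4 equiv) in CH2Cl2 at −78 °C. The aluminium-chelated s-cis imide is shielded on one face by the benzyl group and should give, as the main diastereomer, the endo adduct (S)-4-benzyl-3-{[(1S,2R,4R)-6-[3-(tert-butyldimethylsilyloxy)propyl]-1,5-dimethylbicyclo[2.2.2]oct-5-en-2-yl]carbonyl}-1,3-oxazolidin-2-one F3. F3 is purified to a single stereoisomer by chromatography or crystallisation, so optical purity no longer depends on a catalyst. LiOH and H2O2 in THF/H2O at 0 °C should then remove the auxiliary from F3 and give acid 12.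

3. Step 7. At step 7 dianion formation at the hindered C2 may be incomplete, or radical side reactions may intervene during oxygenation (the C2 radical is homoallylic to the C5=C6 bond). The fallback for step 7 sets out from 11 and comes back at 15. The potassium enolate of ester 11, made with KN(SiMe3)2 in THF at −78 °C, is hydroxylated by polar oxygen transfer from 3-phenyl-2-(phenylsulfonyl)oxaziridine and should give 2,2,2-trifluoroethyl 6-[3-(tert-butyldimethylsilyloxy)propyl]-2-hydroxy-1,5-dimethylbicyclo[2.2.2]oct-5-ene-2-carboxylate F4, with the bridgeheads as in 11 and C2 not controlled. LiAlH4 in Et2O at 0 °C should reduce F4 to 6-[3-(tert-butyldimethylsilyloxy)propyl]-2-(hydroxymethyl)-1,5-dimethylbicyclo[2.2.2]oct-5-en-2-ol F5, and NaIO4 in THF/H2O at 23 °C should cleave the glycol of F5 to ketone 15.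

**Further compounds**

F1 | step 10 | (1R,2S,4S)-6-[3-(tert-butyldimethylsilyloxy)propyl]-2-ethenyl-1,3,3,5-tetramethyl-2-(trimethylsilyloxy)bicyclo[2.2.2]oct-5-ene | C=C[C@]1(O[Si](C)(C)C)C(C)(C)[C@H]2CC[C@]1(C)C(CCCO[Si](C)(C)C(C)(C)C)=C2C
F2 | step 10 | (4aS,8aS)-5-[3-(tert-butyldimethylsilyloxy)propyl]-1,1,4a,6-tetramethyl-2-(trimethylsilyloxy)-1,4,4a,7,8,8a-hexahydronaphthalene | CC(C)(C)[Si](C)(C)OCCCC1=C(C)CC[C@@H]2C(C)(C)C(O[Si](C)(C)C)=CC[C@]12C
F3 | step 5 | (S)-4-benzyl-3-{[(1S,2R,4R)-6-[3-(tert-butyldimethylsilyloxy)propyl]-1,5-dimethylbicyclo[2.2.2]oct-5-en-2-yl]carbonyl}-1,3-oxazolidin-2-one | O=C([C@@H]1C[C@H]2CC[C@]1(C)C(CCCO[Si](C)(C)C(C)(C)C)=C2C)N3[C@@H](Cc4ccccc4)COC3=O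
F4 | step 7 | 2,2,2-trifluoroethyl 6-[3-(tert-butyldimethylsilyloxy)propyl]-2-hydroxy-1,5-dimethylbicyclo[2.2.2]oct-5-ene-2-carboxylate | O=C(OCC(F)(F)F)C1(O)C[C@H]2CC[C@]1(C)C(CCCO[Si](C)(C)C(C)(C)C)=C2C
F5 | step 7 | 6-[3-(tert-butyldimethylsilyloxy)propyl]-2-(hydroxymethyl)-1,5-dimethylbicyclo[2.2.2]oct-5-en-2-ol | OCC1(O)C[C@H]2CC[C@]1(C)C(CCCO[Si](C)(C)C(C)(C)C)=C2C
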